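## The problem

The target 31 is a 6-5-9 tricycle: a cis-fused hydrindane (six-membered ring A, five-membered ring B) whose quaternary ring-fusion carbon also anchors a nine-membered azacycle (ring C) that re-enters ring B through an exocyclic enone. Atoms are numbered along the skeleton as C1 (CHOAc), C2, C3 (C(CH3)OAc), C4, C5 (ring-fusion CH), C6, C7 (C=O), C8=C9, C10, C11, N12, C13, C14, C15 and C16 (quaternary); ring A is C1–C5 plus C16, ring B is C5–C8 plus C16, ring C runs from C8 through N12 to C16, and the face of ring A on which ring B sits is called the top face. Four stereocentres, all S, are needed: C5 and C16 make the cis fusion, C1 carries its acetate on the top face, and C3 carries its acetate on the top face with the methyl group below. C5 and C16 are adjacent and can be set in one ring-forming event; the folded bicycle can then direct a hydride to C1, and a C1 hydroxyl can hand oxygen on to C3, so one chiral-pool stereocentre suffices if it controls C5. The C8=C9 alkene must be E, which is the cis arrangement inside ring C, so its geometry is secure only if the nine-membered ring exists before the alkene is made. The fragile points are the free secondary amine beside a Michael acceptor, the enone toward thiolates and hydrides, the tertiary C3 acetate toward strong acid, and both acetates toward base. The enabling feature is that ring B shares the C5–C16 bond with ring A while C1, next to C16, bears oxygen: with C1 as a ketone, C16 is the α- and C5 the β-carbon of a cyclohexenone, and C6, C7 and C8 can be laid across that enone as one three-carbon unit in which C7 carries a masked carbonyl and C8 the C9–C11 arm.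

## Retrosynthesis

**N12–H.** The amine is unmasked last: 31 comes from the tert-butyl carbamate 30 by acidolysis. A sulfonamide at this stage would need a thiolate, which adds to the enone, and a free amine cannot be carried through the oxidations. The carbamate asks only that both acetates survive brief cold acid.

**C8=C9.** The enone 30 is traced to the saturated C7 ketone 28 through its more substituted silyl enol ether 29 (Saegusa–Ito oxidation). Making the alkene after ring C exists lets the ring impose the E geometry; an open-chain elimination would not. The forward step needs enolisation toward C8 rather than C6; C8 is the more substituted side and C16 offers no competing β-hydrogen.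

**C7=O and the nitrogen group.** Ketone 28 comes from the nosylamide 26 by thiolate cleavage and carbamoylation, and 26 from the vinylsilane 24 by epoxidation and acid-induced loss of silicon. The C7–Si bond is what the key step leaves behind. Keeping C7 masked until ring A is oxidised and ring C is closed means the molecule never holds two enolisable ketones.

**Ring C, N12–C11 and N12–C13.** Both C–N bonds of 24 are cut at once, giving the bis-mesylate 20 and 2-nitrobenzenesulfonamide 21. Cutting at nitrogen removes the medium ring in one operation and leaves two identical three-carbon arms, which simplifies everything upstream. 20 comes from the bis-silyl ether 18 via diol 19. The forward reaction must close a nine-membered ring by SN2; the sulfonamide anion, the trigonal C8 and the quaternary C16 should help.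

**Ring A oxygenation, C3–O and C1–H.** Diacetate 18 is the ester of diol 17. The C3–O bond is traced to epoxy alcohol 16 and allylic alcohol 15, whose C1–H bond is traced to enone 14, the dehydrogenation product of ketone 12. This chain is preferred to direct oxidation of the C3–H bond because each event has a stereochemical reason: hydride enters C1 from the convex face, the C1 hydroxyl delivers oxygen to its own face, and hydride opens the epoxide at secondary C2. It costs the C3 stereocentre of 12, which by then has done its work.

**Ring B, C5–C6 and C8–C16 (key).** 12 is cut across ring B into the α-substituted cyclohexenone 7 and the allenylsilane 11. Against stepwise conjugate addition and alkylation, this cut makes two bonds, ring B, the quaternary centre and the cis fusion in one step, and it places silicon on C7 and the arm on C8 without ambiguity. The precursors hold one stereocentre between them. The forward reaction needs attack anti to the methyl group and capture of the vinyl cation by the enolate before silicon is lost.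

**Enone 7, C16–C15 and the alkene.** 7 is traced to the α-phenylsulfanyl ketone 5 (sulfoxide elimination), which is cut at C16–C15 into ketone 3 and bromide 4. 3 comes from pulegone oxide 2 and so from (R)-pulegone 1 by thiolate-induced loss of acetone. Sulfur does three jobs: it excises the isopropylidene group, directs alkylation to C16 and becomes the leaving group for the alkene. The methyl stereocentre of 1 is never touched.

**Allene 11, C8–C9.** 11 is cut between the allene carbon and its arm into mesylate 9 (from alcohol 8) and the Grignard reagent 10, made from the same bromide 4. Both arms are carried as silyl ethers rather than halides: a 3-halopropyl organometallic would close to cyclopropane, and a hydride step lies downstream.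

## Roads not taken

Alternative 1: Ring C is cut at C10–C11 instead of at nitrogen. In the forward sense the hydrindane A2, which carries a C7 silyl dienol ether (C7(OSi)=C8–C9=C10) and an N-Boc-N-methoxymethyl amine on the C16 arm, is ionised with BF3·OEt2. The N-acyliminium carbon becomes C11, the diene terminus C10 attacks it, ring C closes and the C8=C9 enone is regenerated, giving carbamate A1, which is the same compound as 30. Its merit is real: ring closure and enone installation happen together, no nitrogen protecting-group exchange is needed, and the end game is about four steps shorter than the chosen one. Its weak points are that the nine-membered ring must be paid for in a C–C bond formation by a weak π-nucleophile; that attack through C8 would close a seven-membered ring instead; that the E geometry depends on the diene conformer; and that the carbamate and the tertiary acetate must survive BF3. A2 also leaves the whole ring A/B problem open and needs differentiated arms. Against the shorter end game the chosen plan sets a more dependable ring closure (sulfonamide SN2), an alkene geometry imposed by the ring, and a C7 carbonyl delivered already masked by the annulation.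

Alternative 2: Ring A is cut at C1–C16. The cyclopentenone A4 carries the C13–C15 arm on its β-carbon C16 and a C5 side chain ending in the C1 aldehyde. With SmI2 the ketyl adds to C16, closing ring A, and the samarium enolate and alkoxide are silylated to A3. This forms the quaternary centre and the C1 carbinol in one mild step. It also gives the C7–C8 enol ether regiospecifically, a handle the chosen route has to create by equilibrating silylation; in that respect it is better. Against this, the absolute configuration at C5 needs a separate asymmetric step, where the chosen plan takes it from pulegone. The C1/C16 relationship depends on the ketyl geometry and not on any resident substituent. The β,γ-unsaturated aldehyde of A4 can slip into conjugation. C3 arrives as an exocyclic methylene that still needs face-selective hydration, and the C8 arm and ring C are still to be built. The chosen plan spends four steps on ring A, but each has a stated source of selectivity.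

Alternative 3: Both carbocycles are cut, at C5–C16 and C2–C3. Under a chiral primary amine salt the acyclic triketone A6 undergoes Michael addition of the diketone carbon C16 to the enone β-carbon C5 (ring B), then aldol condensation of the acetyl methyl C2 onto the C3 ketone (ring A), giving the hydrindenedione A5. This is the shortest road to the bicycle, it is catalytic and enantioselective in principle, and A5 already holds the C1 enone with the C3 methyl that the chosen route reaches only after the annulation and a dehydrogenation; there it is better. Its weakness is what follows: the ring-B ketone of A5 sits on C8, not C7, so a 1,2-carbonyl transposition and the attachment of C9–C11 are both needed, with two ketones to tell apart. The catalyst must also set a quaternary centre from a 2-alkyl-1,3-diketone, a demanding case. The chosen plan is longer at the start but its vinylsilane marks C7 as the carbonyl carbon and brings the arm on C8.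

Key step: step 7

Assumption: C8 of 26, 27 and 28 and the epoxide carbons of 25 are formed without control and are written without configuration; both epimers converge because C8 becomes trigonal in 29. TBDPS = tert-butyldiphenylsilyl.

## Route

Step 1
Reactants: 1 (R)-(+)-pulegone
Product: 2 pulegone oxide, (6R)-2,2,6-trimethyl-1-oxaspiro[2.5]octan-4-one (both epimers at the spiro carbon)
Conditions: 30% aq. H2O2, LiOH (cat.), MeOH, 0 °C to rt
Reagents that add atoms: hydrogen peroxide, OO
Why: Weitz–Scheffer nucleophilic epoxidation of the electron-poor tetrasubstituted enone; the methyl stereocentre is remote, and the epimer mixture at the spiro carbon is of no consequence because that carbon becomes an enolate carbon in step 2.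

Step 2
Reactants: 2 pulegone oxide
Product: 3 (5R)-5-methyl-2-(phenylsulfanyl)cyclohexan-1-one (both C2 epimers)
Conditions: PhSNa, THF, reflux; then 1 M HCl
Reagents that add atoms: sodium benzenethiolate, [Na+].[S-]c1ccccc1
Why: Thiolate opens the epoxy ketone at the carbon next to the carbonyl and the tertiary alkoxide fragments by retro-aldol loss of acetone, a known degradation of pulegone oxide; sulfur is left on the future C16 and the methyl stereocentre, β to the carbonyl, cannot epimerise.

Step 3
Reactants: 3 (5R)-5-methyl-2-(phenylsulfanyl)cyclohexan-1-one; 4 (3-bromopropoxy)(tert-butyl)diphenylsilane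
Product: 5 (5R)-2-{3-[(tert-butyldiphenylsilyl)oxy]propyl}-5-methyl-2-(phenylsulfanyl)cyclohexan-1-one (both C2 epimers)
Conditions: NaH, THF–DMF, 0 °C; then 4, rt
Reagents that add atoms: none
Why: The sulfur-stabilised sodium enolate forms at the thio-bearing α-carbon, the more acidic site, and is C-alkylated by the primary bromide (SN2); the configuration of the new quaternary carbon is irrelevant because it becomes sp2 in step 4.

Step 4
Reactants: 5 (5R)-2-{3-[(tert-butyldiphenylsilyl)oxy]propyl}-5-methyl-2-(phenylsulfanyl)cyclohexan-1-one
Product: 7 (R)-2-{3-[(tert-butyldiphenylsilyl)oxy]propyl}-5-methylcyclohex-2-en-1-one, via sulfoxide 6 (not isolated)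
Conditions: mCPBA, CH2Cl2, −78 °C; then CaCO3, toluene, 110 °C
Reagents that add atoms: m-chloroperbenzoic acid, O=C(OO)c1cccc(Cl)c1 (its oxygen is held by 6 only and leaves with sulfur)
Why: Sulfide oxidation and thermal syn-elimination of the α-keto sulfoxide (sulfoxide pyrolysis); elimination should take a ring hydrogen, the usual preference of 2-alkyl-2-(arylsulfinyl)cyclohexanones, to give the endocyclic conjugated enone, and CaCO3 takes up the sulfenic acid.

Step 5
Reactants: 8 3-(trimethylsilyl)prop-2-yn-1-ol
Product: 9 3-(trimethylsilyl)prop-2-yn-1-yl methanesulfonate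
Conditions: MsCl, Et3N, CH2Cl2, 0 °C
Reagents that add atoms: methanesulfonyl chloride, CS(=O)(=O)Cl
Why: Routine sulfonylation of a primary propargylic alcohol; the mesylate is the leaving group for the SN2′ step.

Step 6
Reactants: 9 3-(trimethylsilyl)prop-2-yn-1-yl methanesulfonate; 4 (3-bromopropoxy)(tert-butyl)diphenylsilane
Product: 11 tert-butyldiphenyl{[4-(trimethylsilyl)hexa-4,5-dien-1-yl]oxy}silane, via Grignard reagent 10 (not isolated)
Conditions: 4, Mg, THF, 40 °C; then CuBr, LiBr, THF, −78 °C; then 9, −78 °C to rt
Reagents that add atoms: magnesium, [Mg] (held by 10 only)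
Why: The organocopper reagent from the Grignard reagent and CuBr·LiBr displaces the propargylic mesylate in SN2′ fashion at the silicon-bearing alkyne carbon, the standard synthesis of 1-substituted 1-(trimethylsilyl)allenes; a 3-silyloxypropyl Grignard reagent is stable, whereas a 3-halopropyl one would close to cyclopropane.

Step 7
Reactants: 7 (R)-2-{3-[(tert-butyldiphenylsilyl)oxy]propyl}-5-methylcyclohex-2-en-1-one; 11 tert-butyldiphenyl{[4-(trimethylsilyl)hexa-4,5-dien-1-yl]oxy}silane
Product: 12 cis-fused bicyclic ketone (3R,5S,16S): C1 ketone, C3 methyl on the bottom face, C7=C8 alkene with SiMe3 on C7, 3-(TBDPS-oxy)propyl arms on C8 and on C16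
Conditions: TiCl4 (1.2 equiv), CH2Cl2, −78 °C
Reagents that add atoms: none
Why: TiCl4 binds the enone carbonyl of 7; the CH2 terminus of the allenylsilane (C6) adds to the β-carbon C5, giving a vinyl cation on the central allene carbon stabilised by the adjacent C–Si bond, a 1,2-shift of silicon to that carbon (C7) moves the charge to C8, and the titanium enolate carbon C16 captures it. The closest known reaction type is the Danheiser (trimethylsilyl)cyclopentene annulation of 1-substituted 1-(trimethylsilyl)allenes with 2-alkylcyclohex-2-enones. Ring B closes as a five-membered ring by C-alkylation of the enolate with the tethered vinyl cation, leaving the new alkene C7=C8 inside the ring; because C8 is held to C5 through C6 and C7, the C8–C16 bond can form only on the face that already bears C6, so the fusion is cis. C5 is set by the C3 methyl group: the allene attacks the half-chair enone axially and anti to that methyl, as nucleophiles do with 5-methylcyclohex-2-enone, and C16 follows from C5 through the tether. The step needs silicon on C7 and the arm on C8, which the substitution pattern of the allene fixes; it needs enolate capture to outrun loss of Me3Si+ (conjugate propargylation), which 1-substituted allenes and −78 °C favour; and it needs inert arms, for which bulky, poorly coordinating TBDPS ethers were chosen.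

Step 8
Reactants: 12 cis-fused bicyclic ketone
Product: 14 bicyclic enone (5S,16S) with C1 ketone and C2=C3 alkene bearing the C3 methyl, via trimethylsilyl enol ether 13 (not isolated)
Conditions: LiN(SiMe3)2, Me3SiCl, THF, −78 °C; then Pd(OAc)2, MeCN, rt
Reagents that add atoms: chlorotrimethylsilane, C[Si](C)(C)Cl (its silyl group is held by 13 only)
Why: C16 is quaternary, so the C1 ketone can enolise only toward C2; Saegusa–Ito oxidation of the silyl enol ether removes the C3 hydrogen by β-hydride elimination and gives the C2=C3 enone, deliberately erasing the C3 stereocentre once it has set C5 and C16.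

Step 9
Reactants: 14 bicyclic enone
Product: 15 allylic alcohol (1S,5S,16S), C1 hydroxyl on the top face
Conditions: NaBH4, CeCl3·7H2O, MeOH, −78 to 0 °C
Reagents that add atoms: none
Why: Luche 1,2-reduction; the top face of the carbonyl is screened by ring B (C6 on C5 is 1,3 to C1 and C8 on C16 is next to it), so hydride should add axially from the bottom, convex face in the half-chair that has the C16 arm equatorial, placing the C1 hydroxyl on the top face.

Step 10
Reactants: 15 allylic alcohol
Product: 16 epoxy alcohol (1R,2R,3S,5S,16S), C2–C3 epoxide on the top face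
Conditions: VO(acac)2 (cat.), t-BuOOH, CH2Cl2, 0 °C to rt
Reagents that add atoms: tert-butyl hydroperoxide, CC(C)(C)OO
Why: Hydroxyl-directed epoxidation: the vanadium alkoxide of the C1 alcohol delivers oxygen to the C2=C3 alkene on its own (top) face, fixing the C3–O bond with the methyl group below; the tetrasubstituted vinylsilane is not an allylic alcohol and should not compete.

Step 11
Reactants: 16 epoxy alcohol
Product: 17 cis-1,3-diol (1S,3S,5S,16S), secondary C1 and tertiary C3 hydroxyls on the top face
Conditions: LiAlH4, THF, 0 to 40 °C
Reagents that add atoms: none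
Why: Hydride opens the trisubstituted epoxide by SN2 attack at the secondary carbon C2 from the bottom face (trans-diaxial opening, Fürst–Plattner), leaving oxygen on C3 and giving the cis-1,3-diol; silyl ethers and the vinylsilane are inert to LiAlH4.

Step 12
Reactants: 17 cis-1,3-diol
Product: 18 diacetate (1S,3S,5S,16S)
Conditions: Ac2O, Et3N, DMAP, CH2Cl2, rt to 40 °C
Reagents that add atoms: acetic anhydride, CC(=O)OC(C)=O
Why: DMAP-catalysed acylation with excess anhydride esterifies the secondary and, on warming, the tertiary alcohol, as it does for 1-methylcyclohexanol-type carbinols; no stereocentre is touched.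

Step 13
Reactants: 18 diacetate
Product: 19 diacetate with free 3-hydroxypropyl arms on C8 and C16
Conditions: HF·pyridine, pyridine, THF, 0 °C to rt
Reagents that add atoms: none
Why: Fluoride cleaves both primary silyl ethers; pyridine-buffered HF leaves the acetates and the vinyl–SiMe3 bond intact.

Step 14
Reactants: 19 diacetate diol
Product: 20 bis-mesylate
Conditions: MsCl, Et3N, CH2Cl2, 0 °C
Reagents that add atoms: methanesulfonyl chloride, CS(=O)(=O)Cl
Why: Standard bis-mesylation of the two primary alcohols; the acetates block the ring A oxygens.

Step 15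
Reactants: 20 bis-mesylate; 21 2-nitrobenzenesulfonamide
Product: 24 tricyclic N-nosyl azacycle (1S,3S,5S,16S) with C7–SiMe3 vinylsilane, via C13 nosylamide 22 (not isolated), via C11 nosylamide 23 (not isolated)
Conditions: Cs2CO3, n-Bu4NI (cat.), DMF (0.01 M), 60 °C
Reagents that add atoms: none
Why: Double N-alkylation of the sulfonamide (Richman–Atkins-type cyclisation with the nosyl group): an intermolecular SN2 at either arm is followed by nine-membered ring closure of the N-alkyl nosylamide anion under dilution; the arms are identical, so both orders converge, and the trigonal C8 and quaternary C16 hold them on neighbouring atoms.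

Step 16
Reactants: 24 tricyclic N-nosyl vinylsilane
Product: 26 tricyclic N-nosyl C7 ketone (1S,3S,5S,16S; C8 epimers), via epoxysilane 25 (not isolated)
Conditions: mCPBA, NaHCO3, CH2Cl2, 0 °C; then 1 M HClO4, THF, rt
Reagents that add atoms: m-chloroperbenzoic acid, O=C(OO)c1cccc(Cl)c1 (its oxygen becomes the C7 carbonyl oxygen)
Why: Peracid epoxidation of the vinylsilane gives the α,β-epoxysilane; acid opens it at C8 to a tertiary cation stabilised by the β-silicon, loss of silicon gives the C7 enol and so the ketone on the carbon that bore silicon; nosylamide and acetates tolerate dilute aqueous acid, and the C8 configuration is of no consequence.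

Step 17
Reactants: 26 tricyclic N-nosyl ketone
Product: 28 tricyclic N-Boc C7 ketone (1S,3S,5S,16S; C8 epimers), via amino ketone 27 (not isolated)
Conditions: PhSH, K2CO3, DMF, rt; then Boc2O, rt
Reagents that add atoms: di-tert-butyl dicarbonate, CC(C)(C)OC(=O)OC(=O)OC(C)(C)C
Why: Fukuyama deprotection: thiolate adds to the nitroarene (Meisenheimer complex) and releases the amine with loss of SO2; immediate carbamoylation prevents transannular reactions of the amino ketone, and the exchange is placed before the enone exists because thiolate would add to it.

Step 18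
Reactants: 28 tricyclic N-Boc ketone
Product: 29 C7 trimethylsilyl enol ether with C7=C8 alkene
Conditions: Me3SiCl, Et3N, DMF, 80 °C
Reagents that add atoms: chlorotrimethylsilane, C[Si](C)(C)Cl
Why: Silylation under equilibrating conditions gives the more substituted C7=C8 silyl enol ether, the alkene position the tricycle already held in 24; carbamate and acetates are stable to Me3SiCl/Et3N.

Step 19
Reactants: 29 silyl enol ether
Product: 30 N-Boc derivative of the target, (E)-C8=C9 enone
Conditions: Pd(OAc)2, MeCN, rt to 40 °C
Reagents that add atoms: none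
Why: Saegusa–Ito oxidation: the palladium enolate at C8 can undergo β-hydride elimination only toward C9 because C16 has no hydrogen, and the nine-membered ring allows only the cis-cycloalkene, which is the E enone.

Step 20
Reactants: 30 N-Boc enone
Product: 31 target, (1S,3S,5S,16S,8E)
Conditions: TFA, CH2Cl2, 0 °C; then aq. NaHCO3
Reagents that add atoms: none
Why: Acidolysis of the tert-butyl carbamate; brief cold TFA should spare the secondary and the inductively deactivated tertiary acetate, and the E alkene holds N12 away from C7 and C9, so the free amine does not cyclise.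

## Compound list

1 | (R)-(+)-pulegone | O=C1C[C@H](C)CCC1=C(C)C | starting material
2 | pulegone oxide, (6R)-2,2,6-trimethyl-1-oxaspiro[2.5]octan-4-one, both spiro epimers | O=C1C[C@H](C)CCC12OC2(C)C | intermediate
3 | (5R)-5-methyl-2-(phenylsulfanyl)cyclohexan-1-one, both C2 epimers | O=C1C[C@H](C)CCC1Sc1ccccc1 | intermediate
4 | (3-bromopropoxy)(tert-butyl)diphenylsilane | BrCCCO[Si](c1ccccc1)(c1ccccc1)C(C)(C)C | starting material
5 | (5R)-2-{3-[(tert-butyldiphenylsilyl)oxy]propyl}-5-methyl-2-(phenylsulfanyl)cyclohexan-1-one, both C2 epimers | O=C1C[C@H](C)CCC1(CCCO[Si](c1ccccc1)(c1ccccc1)C(C)(C)C)Sc1ccccc1 | intermediate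
6 | sulfoxide of 5, (5R)-2-{3-[(tert-butyldiphenylsilyl)oxy]propyl}-5-methyl-2-(phenylsulfinyl)cyclohexan-1-one | O=C1C[C@H](C)CCC1(CCCO[Si](c1ccccc1)(c1ccccc1)C(C)(C)C)S(=O)c1ccccc1 | intermediate (not isolated)
7 | (R)-2-{3-[(tert-butyldiphenylsilyl)oxy]propyl}-5-methylcyclohex-2-en-1-one | O=C1C[C@H](C)CC=C1CCCO[Si](c1ccccc1)(c1ccccc1)C(C)(C)C | intermediate
8 | 3-(trimethylsilyl)prop-2-yn-1-ol | OCC#C[Si](C)(C)C | starting material
9 | 3-(trimethylsilyl)prop-2-yn-1-yl methanesulfonate | CS(=O)(=O)OCC#C[Si](C)(C)C | intermediate
10 | {3-[(tert-butyldiphenylsilyl)oxy]propyl}magnesium bromide | Br[Mg]CCCO[Si](c1ccccc1)(c1ccccc1)C(C)(C)C | intermediate (not isolated)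
11 | tert-butyldiphenyl{[4-(trimethylsilyl)hexa-4,5-dien-1-yl]oxy}silane | C=C=C(CCCO[Si](c1ccccc1)(c1ccccc1)C(C)(C)C)[Si](C)(C)C | intermediate
12 | cis-fused bicyclic ketone (3R,5S,16S): C1 ketone, C3 methyl below, C7–SiMe3 on the C7=C8 alkene, 3-(TBDPS-oxy)propyl arms on C8 and C16 | O=C1C[C@H](C)C[C@H]2CC([Si](C)(C)C)=C(CCCO[Si](c3ccccc3)(c3ccccc3)C(C)(C)C)[C@]21CCCO[Si](c1ccccc1)(c1ccccc1)C(C)(C)C | intermediate
13 | C1 trimethylsilyl enol ether of 12 (C1=C2) | C[Si](C)(C)OC1=C[C@H](C)C[C@H]2CC([Si](C)(C)C)=C(CCCO[Si](c3ccccc3)(c3ccccc3)C(C)(C)C)[C@]21CCCO[Si](c1ccccc1)(c1ccccc1)C(C)(C)C | intermediate (not isolated)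
14 | bicyclic enone (5S,16S): C1 ketone, C2=C3 alkene with C3 methyl | O=C1C=C(C)C[C@H]2CC([Si](C)(C)C)=C(CCCO[Si](c3ccccc3)(c3ccccc3)C(C)(C)C)[C@]21CCCO[Si](c1ccccc1)(c1ccccc1)C(C)(C)C | intermediate
15 | allylic alcohol (1S,5S,16S), C1–OH on the top face | O[C@H]1C=C(C)C[C@H]2CC([Si](C)(C)C)=C(CCCO[Si](c3ccccc3)(c3ccccc3)C(C)(C)C)[C@]21CCCO[Si](c1ccccc1)(c1ccccc1)C(C)(C)C | intermediate
16 | epoxy alcohol (1R,2R,3S,5S,16S), C2–C3 epoxide and C1–OH on the top face | O[C@H]1[C@H]3O[C@@]3(C)C[C@H]2CC([Si](C)(C)C)=C(CCCO[Si](c3ccccc3)(c3ccccc3)C(C)(C)C)[C@]21CCCO[Si](c1ccccc1)(c1ccccc1)C(C)(C)C | intermediate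
17 | cis-1,3-diol (1S,3S,5S,16S), C1–OH and C3–OH on the top face, C3 methyl below | O[C@H]1C[C@@](C)(O)C[C@H]2CC([Si](C)(C)C)=C(CCCO[Si](c3ccccc3)(c3ccccc3)C(C)(C)C)[C@]21CCCO[Si](c1ccccc1)(c1ccccc1)C(C)(C)C | intermediate
18 | C1,C3-diacetate of 17 | CC(=O)O[C@H]1C[C@@](C)(OC(C)=O)C[C@H]2CC([Si](C)(C)C)=C(CCCO[Si](c3ccccc3)(c3ccccc3)C(C)(C)C)[C@]21CCCO[Si](c1ccccc1)(c1ccccc1)C(C)(C)C | intermediate
19 | diacetate with 3-hydroxypropyl arms on C8 and C16 | CC(=O)O[C@H]1C[C@@](C)(OC(C)=O)C[C@H]2CC([Si](C)(C)C)=C(CCCO)[C@]21CCCO | intermediate
20 | bis-mesylate of 19 | CC(=O)O[C@H]1C[C@@](C)(OC(C)=O)C[C@H]2CC([Si](C)(C)C)=C(CCCOS(C)(=O)=O)[C@]21CCCOS(C)(=O)=O | intermediate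
21 | 2-nitrobenzenesulfonamide | NS(=O)(=O)c1ccccc1[N+](=O)[O-] | starting material
22 | mono-alkylated nosylamide, nitrogen on C13 (C16 arm), mesylate left on C11 | CC(=O)O[C@H]1C[C@@](C)(OC(C)=O)C[C@H]2CC([Si](C)(C)C)=C(CCCOS(C)(=O)=O)[C@]21CCCNS(=O)(=O)c1ccccc1[N+](=O)[O-] | intermediate (not isolated)
23 | mono-alkylated nosylamide, nitrogen on C11 (C8 arm), mesylate left on C13 | CC(=O)O[C@H]1C[C@@](C)(OC(C)=O)C[C@H]2CC([Si](C)(C)C)=C(CCCNS(=O)(=O)c3ccccc3[N+](=O)[O-])[C@]21CCCOS(C)(=O)=O | intermediate (not isolated)
24 | tricyclic N-nosyl azacycle (1S,3S,5S,16S), C7–SiMe3 on the C7=C8 alkene | CC(=O)O[C@H]1C[C@@](C)(OC(C)=O)C[C@H]2CC([Si](C)(C)C)=C3CCCN(S(=O)(=O)c4ccccc4[N+](=O)[O-])CCC[C@@]321 | intermediate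
25 | C7–C8 epoxysilane of 24 (epoxide face not assigned) | CC(=O)O[C@H]1C[C@@](C)(OC(C)=O)C[C@H]2CC5([Si](C)(C)C)OC35CCCN(S(=O)(=O)c4ccccc4[N+](=O)[O-])CCC[C@@]321 | intermediate (not isolated)
26 | tricyclic N-nosyl C7 ketone (1S,3S,5S,16S), C8 epimers | CC(=O)O[C@H]1C[C@@](C)(OC(C)=O)C[C@H]2CC(=O)C3CCCN(S(=O)(=O)c4ccccc4[N+](=O)[O-])CCC[C@@]321 | intermediate
27 | tricyclic amino ketone (free N12–H), C8 epimers | CC(=O)O[C@H]1C[C@@](C)(OC(C)=O)C[C@H]2CC(=O)C3CCCNCCC[C@@]321 | intermediate (not isolated)
28 | tricyclic N-Boc C7 ketone (1S,3S,5S,16S), C8 epimers | CC(=O)O[C@H]1C[C@@](C)(OC(C)=O)C[C@H]2CC(=O)C3CCCN(C(=O)OC(C)(C)C)CCC[C@@]321 | intermediate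
29 | C7 trimethylsilyl enol ether of 28 (C7=C8) | CC(=O)O[C@H]1C[C@@](C)(OC(C)=O)C[C@H]2CC(O[Si](C)(C)C)=C3CCCN(C(=O)OC(C)(C)C)CCC[C@@]321 | intermediate
30 | N-Boc derivative of the target, (E)-C8=C9 enone | CC(=O)O[C@H]1C[C@@](C)(OC(C)=O)C[C@H]2CC(=O)/C3=C/CCN(C(=O)OC(C)(C)C)CCC[C@@]321 | intermediate
31 | target, (1S,3S,5S,16S,8E) | CC(=O)O[C@H]1C[C@@](C)(OC(C)=O)C[C@H]2CC(=O)/C3=C/CCNCCC[C@@]321 | target

## Step count and least certain steps

Total step count: 20 (steps 1–20). Longest linear sequence: 18 steps from 1 (steps 1–4 and 7–20); the allene branch is 2 steps (5 and 6).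

**Step 7 (key).** The vinyl cation may lose Me3Si+ before the enolate captures it (conjugate propargylation instead of annulation). Addition to the α-branched, TiCl4-bound enone may also be slow enough for Lewis-acid oligomerisation of the allene to compete. Fallback: the annulation is moved to the unbranched enone, where ring closure onto a secondary enolate carbon is faster, and the C16 arm is added afterwards. It sets out from 3: oxidation gives the sulfoxide F1 and pyrolysis gives (R)-5-methylcyclohex-2-en-1-one F2. TiCl4-promoted annulation of F2 with 11 gives the cis-fused ketone with hydrogen on C16 F3. This is deprotonated at C16 under equilibrating conditions (KOtBu, THF–t-BuOH; the enolate is extended through C8=C7) and alkylated with 4 on the convex face, which returns to the route at 12.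

**Step 4.** The syn-elimination may run toward the side chain and give the exocyclic alkylidene ketone. Fallback: from 3 through the sulfoxide F1 to the enone F2 as above; α-iodination (I2, pyridine) gives (R)-2-iodo-5-methylcyclohex-2-en-1-one F4. Negishi coupling (PdCl2(dppf) cat.) with the organozinc chloride F5, made from Grignard reagent 10 and ZnCl2, returns to the route at 7.

**Step 9.** Hydride may be delivered to the top face through the conformer with the C16 arm axial, giving the C1 epimer. Fallback: from 14, the C1-epimeric allylic alcohol F6 is inverted by Mitsunobu esterification (PPh3, DIAD, 4-nitrobenzoic acid) to the 4-nitrobenzoate F7, and methanolysis (K2CO3, MeOH) returns to the route at 15.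

**Step 15.** The ring-closing second alkylation is slow for a nine-membered ring, so intermolecular alkylation and base-induced elimination of the remaining mesylate can take over. Fallback: the two C–N bonds are made separately and without base from diol 19. Fukuyama–Mitsunobu reaction with 21 (PPh3, DIAD) gives the hydroxy nosylamide with nitrogen on C13 F8 and its regioisomer with nitrogen on C11 F9. Both close in a second, intramolecular Mitsunobu reaction run on its own under high dilution, returning to the route at 24.

**Step 19 (with step 18).** Palladation of the hindered tetrasubstituted enol ether at C8 may be slower than its hydrolysis back to 28. Fallback: from 29, PhSeCl (CH2Cl2, −78 °C) gives the α-phenylselanyl ketone F10; oxidation (H2O2, pyridine) gives the selenoxide F11, whose syn-elimination can likewise run only toward C9 and returns to the route at 30.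

## Further compounds

F1 | step 7 | (5R)-5-methyl-2-(phenylsulfinyl)cyclohexan-1-one | O=C1C[C@H](C)CCC1S(=O)c1ccccc1
F2 | step 7 | (R)-5-methylcyclohex-2-en-1-one | O=C1C[C@H](C)CC=C1
F3 | step 7 | cis-fused bicyclic ketone (3R,5S,16S) with hydrogen on C16, C7–SiMe3, 3-(TBDPS-oxy)propyl arm on C8 | O=C1C[C@H](C)C[C@H]2CC([Si](C)(C)C)=C(CCCO[Si](c3ccccc3)(c3ccccc3)C(C)(C)C)[C@H]21
F4 | step 4 | (R)-2-iodo-5-methylcyclohex-2-en-1-one | O=C1C[C@H](C)CC=C1I
F5 | step 4 | {3-[(tert-butyldiphenylsilyl)oxy]propyl}zinc chloride | Cl[Zn]CCCO[Si](c1ccccc1)(c1ccccc1)C(C)(C)C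
F6 | step 9 | C1 epimer of 15 (C1–OH on the bottom face) | O[C@@H]1C=C(C)C[C@H]2CC([Si](C)(C)C)=C(CCCO[Si](c3ccccc3)(c3ccccc3)C(C)(C)C)[C@]21CCCO[Si](c1ccccc1)(c1ccccc1)C(C)(C)C
F7 | step 9 | 4-nitrobenzoate of 15 (ester oxygen on the top face) | O=C(O[C@H]1C=C(C)C[C@H]2CC([Si](C)(C)C)=C(CCCO[Si](c3ccccc3)(c3ccccc3)C(C)(C)C)[C@]21CCCO[Si](c1ccccc1)(c1ccccc1)C(C)(C)C)c1ccc(cc1)[N+](=O)[O-]
F8 | step 15 | hydroxy nosylamide, nitrogen on C13, hydroxyl on C11 | CC(=O)O[C@H]1C[C@@](C)(OC(C)=O)C[C@H]2CC([Si](C)(C)C)=C(CCCO)[C@]21CCCNS(=O)(=O)c1ccccc1[N+](=O)[O-]
F9 | step 15 | hydroxy nosylamide, nitrogen on C11, hydroxyl on C13 | CC(=O)O[C@H]1C[C@@](C)(OC(C)=O)C[C@H]2CC([Si](C)(C)C)=C(CCCNS(=O)(=O)c3ccccc3[N+](=O)[O-])[C@]21CCCO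
F10 | step 19 | C8 phenylselanyl derivative of 28 (C8 configuration not assigned) | CC(=O)O[C@H]1C[C@@](C)(OC(C)=O)C[C@H]2CC(=O)C3([Se]c4ccccc4)CCCN(C(=O)OC(C)(C)C)CCC[C@@]321
F11 | step 19 | selenoxide of F10 | CC(=O)O[C@H]1C[C@@](C)(OC(C)=O)C[C@H]2CC(=O)C3([Se](=O)c4ccccc4)CCCN(C(=O)OC(C)(C)C)CCC[C@@]321
A1 | alternative 1 | N-Boc derivative of the target (identical with 30) | CC(=O)O[C@H]1C[C@@](C)(OC(C)=O)C[C@H]2CC(=O)/C3=C/CCN(C(=O)OC(C)(C)C)CCC[C@@]321
A2 | alternative 1 | bicyclic diacetate with C7 tert-butyldimethylsilyl dienol ether (C7=C8–C9=C10) and N-Boc-N-(methoxymethyl)aminopropyl arm on C16 | CC(=O)O[C@H]1C[C@@](C)(OC(C)=O)C[C@H]2CC(O[Si](C)(C)C(C)(C)C)=C(C=C)[C@]21CCCN(COC)C(=O)OC(C)(C)C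
A3 | alternative 2 | cis-hydrindane bis-silyl derivative (C1 trimethylsilyl ether, C7–C8 trimethylsilyl enol ether, C3 exocyclic methylene, TBDPS-oxypropyl arm on C16) | C[Si](C)(C)O[C@H]1CC(=C)C[C@H]2CC(O[Si](C)(C)C)=C[C@]21CCCO[Si](C(C)(C)C)(c1ccccc1)c1ccccc1
A4 | alternative 2 | cyclopentenone aldehyde: C16 arm on the enone β-carbon, C5 side chain CH2–C(=CH2)–CH2–CHO | O=CCC(=C)C[C@H]1CC(=O)C=C1CCCO[Si](C(C)(C)C)(c1ccccc1)c1ccccc1
A5 | alternative 3 | cis-fused hydrindenedione (C1 enone, C8 ketone, N-Boc-aminopropyl arm on C16) | O=C1C=C(C)C[C@H]2CCC(=O)[C@]21CCCNC(=O)OC(C)(C)C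
A6 | alternative 3 | acyclic triketone, tert-butyl N-[(7E)-4-acetyl-5,10-dioxoundec-7-en-1-yl]carbamate | CC(=O)C(CCCNC(=O)OC(C)(C)C)C(=O)CC/C=C/C(C)=O
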